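## Retrosynthetic overview

1. The route rests on ring D, a cis 1,4-dioxane fused to ring C: C8' (CH2OH) sits on O3', meta to the C1'–C7 branch, and C7' (catechol ring E) on O4', para to it. A C1' ester therefore makes O4' the poorer donor, and a carbene is taken up by O3'.
2. Ring D is made first: ethyl diazoacetate inserts its carbon into racemic 2-aryl-1,3-benzodioxole 5 (oxonium ylide, [1,2]-Stevens shift), forming O3'–C8' and C7'–C8'. C8' is then turned cis by kinetic protonation.
3. Ring B is made second: C7–C8 by an auxiliary-controlled syn glycolate aldol between ring C aldehyde 13 and ring A imide 17, then the O–C(aryl) bond by copper-catalysed etherification (trans ring).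
4. The (E)-propenal is made last from a ring A vinyl group by cross-metathesis, and one fluoride step frees the catechol and both CH2OH groups.
5. Benzodioxole 5 comes from 3,4-dihydroxybenzaldehyde and methyl 3,4-dihydroxybenzoate by silylation, acetalisation and acetal exchange.

Key step: step 4

Remarks on the chemistry
- Locants: ring A is the cinnamaldehyde arene; its oxygen para to the side chain carries C8 and its meta oxygen carries C7. Ring B is the trans dioxane (C7, C8, C9 = CH2OH). Ring C is the central arene (C1' carries C7; O3' meta and O4' para to C1'). Ring D is the cis dioxane (C7', C8', C9'). Ring E is the catechol. The target is 7S,8S,7'R,8'S. The descriptors at C8 and C8' change with the oxidation level of C9 and C9' although the spatial arrangement does not.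
- Ring E is carried as its bis(triisopropylsilyl) ether and not as an acetal-type ether. The alkyl oxygen of an acyclic acetal is a better carbene acceptor than the aryl acetal oxygen O3' and would undergo the same insertion in competition.
- The acetal carbon of 5 is racemic and is not resolved, because step 4 passes through a planar cation.
- The enantiomer of the ligand in step 4 is chosen to lead to the (7'R) series drawn. The first runs will show the sense of induction.

## Route

Step 1
Reactants: 1 3,4-dihydroxybenzaldehyde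
Product: 2 3,4-bis(triisopropylsilyloxy)benzaldehyde
Conditions: TIPSCl (2.5 equiv), imidazole (5 equiv), DMF, rt to 40 °C
Reagents that add atoms: triisopropylsilyl chloride, CC(C)[Si](Cl)(C(C)C)C(C)C
Why: Imidazole-promoted silyl ether formation at both phenols; the bulky, weakly basic silyl ethers offer the carbene of step 4 no competing oxygen and should survive carbonate at 110 °C in step 14.

Step 2
Reactants: 2 3,4-bis(triisopropylsilyloxy)benzaldehyde
Product: 3 3,4-bis(triisopropylsilyloxy)benzaldehyde dimethyl acetal
Conditions: HC(OMe)3, MeOH, PPTS (cat.), rt; Et3N quench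
Reagents that add atoms: trimethyl orthoformate, COC(OC)OC; methanol, CO
Why: Acid-catalysed acetalisation of an electron-rich aldehyde, driven by the orthoformate as water scavenger, under acid mild enough for aryl silyl ethers.

Step 3
Reactants: 3 3,4-bis(triisopropylsilyloxy)benzaldehyde dimethyl acetal; 4 methyl 3,4-dihydroxybenzoate
Product: 5 methyl 2-[3,4-bis(triisopropylsilyloxy)phenyl]-1,3-benzodioxole-5-carboxylate (racemic at the acetal carbon)
Conditions: PPTS (10 mol %), toluene, 110 °C, methanol removed over 4 Å MS; isolation on Et3N-deactivated silica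
Reagents that add atoms: none
Why: Acid-catalysed acetal exchange: the catechol replaces both methoxy groups through the 4-silyloxybenzylidene oxocarbenium ion and removal of methanol drives closure of the five-membered acetal, whose new stereocentre is formed racemic and need not be controlled.

Step 4
Reactants: 5 methyl 2-[3,4-bis(triisopropylsilyloxy)phenyl]-1,3-benzodioxole-5-carboxylate; 6 ethyl diazoacetate
Product: 8 trans ring C/D/E diester (7'R,8'S), via oxonium ylide 7 (not isolated)
Conditions: (CuOTf)2·C6H6 (5 mol % Cu), 2,2'-isopropylidenebis(4-tert-butyl-2-oxazoline) (6 mol %, using the enantiomer that gives 8), 4 Å MS, CH2Cl2, 0 °C to rt, 6 (3 equiv) by syringe pump over 10 h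
Reagents that add atoms: none
Why: Proposed new method: the CuOTf–bisoxazoline carbene formed from 6 is attacked by O3' of 5, the ring C oxygen that is not conjugated with the para ester, to give copper-associated oxonium ylide 7, which cleaves its O3'–C(acetal) bond to a 4-silyloxybenzylidene oxocarbenium ion held on O4' and a copper enolate held on O3' that recombine at carbon, a [1,2]-Stevens shift creating O3'–C8' and C7'–C8'. The closest known reaction type is the Rh2(OAc)4- or copper-catalysed ring expansion of 2-aryl-1,3-dioxolanes to 1,4-dioxanes with diazo esters, and in asymmetric form the copper–bisoxazoline ring expansion of 2-aryloxetanes; neither has been shown on an aryl acetal oxygen. Ring D closes in the recombination, a 6-endo-trig (enolexo) attack of the enolate carbon on the oxocarbenium carbon that expands the five-membered acetal ring by one carbon. C7' is set there: the planar cation has lost the configuration of racemic 5, so both enantiomers converge, and the tert-butyl-bisoxazoline on copper selects the enolate face and, through the compact six-membered transition state, the cation face; C8' is expected mainly trans and is reset in step 5, so any cis epimer formed alongside is carried on unseparated. The step needs O3' over O4' selectivity, secured by the C1' ester, selectivity over the ring E oxygens, secured by their bulky and weakly basic triisopropylsilyl groups, and ylide formation over carbene dimerisation or arene cyclopropanation, favoured by copper and slow addition of 6.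

Step 5
Reactants: 8 trans ring C/D/E diester (with any cis epimer from step 4)
Product: 10 cis ring C/D/E diester (7'R,8'R), via lithium enolate 9 (not isolated)
Conditions: LiN(iPr)2 (1.3 equiv), THF, −78 °C, 20 min; then 2,6-di-tert-butyl-4-methylphenol (3 equiv) in THF, −78 °C
Reagents that add atoms: none
Why: Kinetic protonation of an ester enolate: allylic 1,3-strain with the enolate oxygens holds the C7' aryl group pseudoaxial in planar enolate 9, so the bulky phenol delivers the proton to C8' from the face opposite ring E and the ester ends up cis to the aryl group, while C7' is untouched as long as the enolate is kept at −78 °C.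

Step 6
Reactants: 10 cis ring C/D/E diester
Product: 11 cis diol (7'R,8'S; ring C CH2OH and C9' OH)
Conditions: iBu2AlH (6 equiv), CH2Cl2, −78 to 0 °C; aq. potassium sodium tartrate
Reagents that add atoms: none
Why: Hydride reduction of both esters to primary alcohols; the aluminium alkoxide intermediates are not basic enough to epimerise C8', so the cis relationship is carried into the diol.

Step 7
Reactants: 11 cis diol
Product: 12 cis hydroxy aldehyde (ring C CHO, free C9' OH)
Conditions: MnO2 (activated, 15 equiv), CH2Cl2, rt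
Reagents that add atoms: none
Why: Chemoselective MnO2 oxidation of the benzylic alcohol only; the saturated C9' alcohol is inert to this reagent.

Step 8
Reactants: 12 cis hydroxy aldehyde
Product: 13 ring C/D/E aldehyde with C9' OTBS
Conditions: TBSCl (1.3 equiv), imidazole, CH2Cl2, 0 °C to rt
Reagents that add atoms: tert-butyldimethylsilyl chloride, CC(C)(C)[Si](C)(C)Cl
Why: Standard silyl ether formation at the remaining primary alcohol, so that every protecting group in the molecule falls to fluoride at the end.

Step 9
Reactants: 14 3-bromo-4-hydroxybenzaldehyde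
Product: 15 2-bromo-4-vinylphenol
Conditions: Ph3PCH3Br (2.5 equiv), KOtBu (2.5 equiv), THF, 0 °C to rt; used at once
Reagents that add atoms: methyltriphenylphosphonium bromide, C[P+](c1ccccc1)(c1ccccc1)c1ccccc1.[Br-]
Why: Wittig methylenation, with the excess base covering the phenol; the vinyl group is an inert placeholder for the enal through steps 10 to 14.

Step 10
Reactants: 15 2-bromo-4-vinylphenol; 16 (R)-4-benzyl-3-(chloroacetyl)oxazolidin-2-one
Product: 17 (R)-4-benzyl-3-[(2-bromo-4-vinylphenoxy)acetyl]oxazolidin-2-one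
Conditions: K2CO3 (1.5 equiv), NaI (10 mol %), acetone, rt
Reagents that add atoms: none
Why: Williamson etherification: iodide-catalysed SN2 displacement of the activated α-chloride by the phenoxide under weakly basic, non-nucleophilic conditions that leave the imide intact.

Step 11
Reactants: 17 (R)-4-benzyl-3-[(2-bromo-4-vinylphenoxy)acetyl]oxazolidin-2-one (1.5 equiv); 13 ring C/D/E aldehyde with C9' OTBS
Product: 19 syn aldol adduct (7S,8R), via dibutylboron enolate 18 (not isolated)
Conditions: Bu2BOTf, iPr2NEt, CH2Cl2, −78 to 0 °C; then 13, −78 to 0 °C; pH 7 buffer, MeOH, H2O2, 0 °C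
Reagents that add atoms: none
Why: Evans syn aldol: Z boron enolate 18 reacts through a closed Zimmerman–Traxler transition state on the face away from the benzyl group of the (R)-auxiliary, which sets C8 and C7 together (syn) independently of the remote ring D centres; adducts of any minor enantiomer of 13 would be diastereomers and are removed here.

Step 12
Reactants: 19 syn aldol adduct
Product: 20 diol (7S,8S; free C7 OH and C9 OH)
Conditions: LiBH4 (2 equiv), MeOH (2 equiv), THF, 0 °C
Reagents that add atoms: none
Why: Reductive cleavage of the N-acyl oxazolidinone at the exocyclic carbonyl gives the primary C9 alcohol and returns the auxiliary without touching C7 or C8.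

Step 13
Reactants: 20 diol
Product: 21 C9 OTBS ether with free C7 OH
Conditions: TBSCl (1.1 equiv), imidazole, CH2Cl2, 0 °C
Reagents that add atoms: tert-butyldimethylsilyl chloride, CC(C)(C)[Si](C)(C)Cl
Why: Steric selection in silyl ether formation: the primary C9 hydroxyl reacts much faster than the flanked secondary benzylic C7 hydroxyl.

Step 14
Reactants: 21 C9 OTBS ether with free C7 OH
Product: 22 fully silylated ring A–E compound with ring A vinyl group (7S,8S,7'R,8'S)
Conditions: CuI (10 mol %), 3,4,7,8-tetramethyl-1,10-phenanthroline (20 mol %), Cs2CO3 (2 equiv), toluene, 110 °C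
Reagents that add atoms: none
Why: Copper-catalysed intramolecular Ullmann-type O-arylation of the C7 alkoxide with the ortho bromide closes six-membered ring B with retention at C7, so the syn aldol relationship becomes the trans ring and the new aryl oxygen is the one meta to the vinyl group.

Step 15
Reactants: 22 fully silylated ring A–E vinyl compound; 23 (E)-crotonaldehyde (10 equiv)
Product: 24 fully silylated (E)-enal
Conditions: second-generation Hoveyda–Grubbs catalyst RuCl2(H2IMes)(=CH–C6H4-2-OiPr) (5 mol %), CH2Cl2, 40 °C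
Reagents that add atoms: none
Why: Olefin cross-metathesis of the electron-rich styrene with excess crotonaldehyde releases propene and should give the conjugated E enal, the thermodynamically favoured isomer.

Step 16
Reactants: 24 fully silylated (E)-enal
Product: 25 target CNP0302404.1
Conditions: Bu4NF (6 equiv), AcOH (6 equiv), THF, 0 °C to rt, under argon
Reagents that add atoms: none
Why: Fluoride-mediated desilylation of the two aryl triisopropylsilyl and two primary tert-butyldimethylsilyl ethers; acetic acid buffering keeps the freed catechol from opening cis ring D through a para-quinone methide and from adding to the enal.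

## Compound list

1 | 3,4-dihydroxybenzaldehyde | O=Cc1ccc(O)c(O)c1 | starting material
2 | 3,4-bis(triisopropylsilyloxy)benzaldehyde | O=Cc1ccc(O[Si](C(C)C)(C(C)C)C(C)C)c(O[Si](C(C)C)(C(C)C)C(C)C)c1 | intermediate
3 | 3,4-bis(triisopropylsilyloxy)benzaldehyde dimethyl acetal | COC(OC)c1ccc(O[Si](C(C)C)(C(C)C)C(C)C)c(O[Si](C(C)C)(C(C)C)C(C)C)c1 | intermediate
4 | methyl 3,4-dihydroxybenzoate | COC(=O)c1ccc(O)c(O)c1 | starting material
5 | methyl 2-[3,4-bis(triisopropylsilyloxy)phenyl]-1,3-benzodioxole-5-carboxylate (racemic) | COC(=O)c1ccc2c(c1)OC(c1ccc(O[Si](C(C)C)(C(C)C)C(C)C)c(O[Si](C(C)C)(C(C)C)C(C)C)c1)O2 | intermediate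
6 | ethyl diazoacetate | CCOC(=O)C=[N+]=[N-] | starting material
7 | oxonium ylide at O3' of 5, copper-associated (not isolated) | COC(=O)c1ccc2c(c1)[O+]([CH-]C(=O)OCC)C(c1ccc(O[Si](C(C)C)(C(C)C)C(C)C)c(O[Si](C(C)C)(C(C)C)C(C)C)c1)O2 | intermediate
8 | trans ring C/D/E diester: 2-ethyl 7-methyl (2S,3R)-3-[3,4-bis(triisopropylsilyloxy)phenyl]-2,3-dihydro-1,4-benzodioxine-2,7-dicarboxylate (7'R,8'S) | COC(=O)c1ccc2c(c1)O[C@H](C(=O)OCC)[C@@H](c1ccc(O[Si](C(C)C)(C(C)C)C(C)C)c(O[Si](C(C)C)(C(C)C)C(C)C)c1)O2 | intermediate
9 | lithium enolate of 8, C8' planar, C7' R (not isolated) | COC(=O)c1ccc2c(c1)OC(=C([O-])OCC)[C@@H](c1ccc(O[Si](C(C)C)(C(C)C)C(C)C)c(O[Si](C(C)C)(C(C)C)C(C)C)c1)O2.[Li+] | intermediate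
10 | cis ring C/D/E diester: 2-ethyl 7-methyl (2R,3R)-3-[3,4-bis(triisopropylsilyloxy)phenyl]-2,3-dihydro-1,4-benzodioxine-2,7-dicarboxylate (7'R,8'R) | COC(=O)c1ccc2c(c1)O[C@@H](C(=O)OCC)[C@@H](c1ccc(O[Si](C(C)C)(C(C)C)C(C)C)c(O[Si](C(C)C)(C(C)C)C(C)C)c1)O2 | intermediate
11 | cis diol: ring C CH2OH and C9' OH (7'R,8'S) | OCc1ccc2c(c1)O[C@@H](CO)[C@@H](c1ccc(O[Si](C(C)C)(C(C)C)C(C)C)c(O[Si](C(C)C)(C(C)C)C(C)C)c1)O2 | intermediate
12 | cis hydroxy aldehyde: (2R,3S)-2-[3,4-bis(triisopropylsilyloxy)phenyl]-3-(hydroxymethyl)-2,3-dihydro-1,4-benzodioxine-6-carbaldehyde | O=Cc1ccc2c(c1)O[C@@H](CO)[C@@H](c1ccc(O[Si](C(C)C)(C(C)C)C(C)C)c(O[Si](C(C)C)(C(C)C)C(C)C)c1)O2 | intermediate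
13 | C9' tert-butyldimethylsilyl ether of 12 | O=Cc1ccc2c(c1)O[C@@H](CO[Si](C)(C)C(C)(C)C)[C@@H](c1ccc(O[Si](C(C)C)(C(C)C)C(C)C)c(O[Si](C(C)C)(C(C)C)C(C)C)c1)O2 | intermediate
14 | 3-bromo-4-hydroxybenzaldehyde | O=Cc1ccc(O)c(Br)c1 | starting material
15 | 2-bromo-4-vinylphenol | C=Cc1ccc(O)c(Br)c1 | intermediate
16 | (R)-4-benzyl-3-(chloroacetyl)oxazolidin-2-one | O=C(CCl)N1C(=O)OC[C@H]1Cc1ccccc1 | starting material
17 | (R)-4-benzyl-3-[(2-bromo-4-vinylphenoxy)acetyl]oxazolidin-2-one | C=Cc1ccc(OCC(=O)N2C(=O)OC[C@H]2Cc2ccccc2)c(Br)c1 | intermediate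
18 | (Z)-dibutylboron enolate of 17 (not isolated) | C=Cc1ccc(O/C=C(\OB(CCCC)CCCC)N2C(=O)OC[C@H]2Cc2ccccc2)c(Br)c1 | intermediate
19 | syn aldol adduct (7S,8R): C7 OH, C8 O-(2-bromo-4-vinylphenyl), C9 acyl oxazolidinone | O[C@@H](c1ccc2c(c1)O[C@@H](CO[Si](C)(C)C(C)(C)C)[C@@H](c1ccc(O[Si](C(C)C)(C(C)C)C(C)C)c(O[Si](C(C)C)(C(C)C)C(C)C)c1)O2)[C@H](C(=O)N1C(=O)OC[C@H]1Cc1ccccc1)Oc1ccc(C=C)cc1Br | intermediate
20 | diol (7S,8S): C7 OH and C9 OH | O[C@@H](c1ccc2c(c1)O[C@@H](CO[Si](C)(C)C(C)(C)C)[C@@H](c1ccc(O[Si](C(C)C)(C(C)C)C(C)C)c(O[Si](C(C)C)(C(C)C)C(C)C)c1)O2)[C@H](CO)Oc1ccc(C=C)cc1Br | intermediate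
21 | C9 tert-butyldimethylsilyl ether of 20, free C7 OH | O[C@@H](c1ccc2c(c1)O[C@@H](CO[Si](C)(C)C(C)(C)C)[C@@H](c1ccc(O[Si](C(C)C)(C(C)C)C(C)C)c(O[Si](C(C)C)(C(C)C)C(C)C)c1)O2)[C@H](CO[Si](C)(C)C(C)(C)C)Oc1ccc(C=C)cc1Br | intermediate
22 | fully silylated ring A–E compound with ring A vinyl group (7S,8S,7'R,8'S) | C=Cc1ccc2c(c1)O[C@@H](c1ccc3c(c1)O[C@@H](CO[Si](C)(C)C(C)(C)C)[C@@H](c1ccc(O[Si](C(C)C)(C(C)C)C(C)C)c(O[Si](C(C)C)(C(C)C)C(C)C)c1)O3)[C@H](CO[Si](C)(C)C(C)(C)C)O2 | intermediate
23 | (E)-crotonaldehyde | C/C=C/C=O | starting material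
24 | fully silylated (E)-enal | O=C/C=C/c1ccc2c(c1)O[C@@H](c1ccc3c(c1)O[C@@H](CO[Si](C)(C)C(C)(C)C)[C@@H](c1ccc(O[Si](C(C)C)(C(C)C)C(C)C)c(O[Si](C(C)C)(C(C)C)C(C)C)c1)O3)[C@H](CO[Si](C)(C)C(C)(C)C)O2 | intermediate
25 | CNP0302404.1 (7S,8S,7'R,8'S) | O=C/C=C/c1ccc2c(c1)O[C@@H](c1ccc3c(c1)O[C@@H](CO)[C@@H](c1ccc(O)c(O)c1)O3)[C@H](CO)O2 | target

## Step count and risks

Total step count: 16. Longest linear sequence: 14 (steps 1 to 8 and 11 to 16).

Steps most likely to fail:

1. Step 4 (Proposed new method). The weakly basic aryl acetal oxygen may fail to intercept the carbene, which then dimerises. The carbene may be taken up at O4', giving the regioisomeric ring. The ion pair may recombine without face control, so that C7' forms racemic. The fallback uses known reactions and runs from 2 back to 8. Methyl 4-bromo-3-hydroxybenzoate is alkylated with (S)-4-benzyl-3-(chloroacetyl)oxazolidin-2-one (K2CO3, NaI, acetone) to give the aryloxyacetyl imide F1. An Evans syn aldol addition of F1 (Bu2BOTf, iPr2NEt, CH2Cl2, −78 °C) to aldehyde 2 gives the syn adduct F2, in which the auxiliary fixes C7' as R. EtOMgBr in EtOH/THF at 0 °C replaces the auxiliary by the ethyl ester to give the hydroxy ester F3. A palladium-catalysed intramolecular etherification (Pd(OAc)2, 2-(di-tert-butylphosphino)-1,1'-binaphthyl, K3PO4, toluene, 70 °C) joins the C7' oxygen to C4' with retention. It delivers trans diester 8, which enters step 5.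

2. Step 5. Enolate 9 may expel the O4' aryloxide, a β-elimination that opens ring D and erases C7', or the proton may be delivered to both faces. The fallback runs from 8 back to 10 and avoids a free ester enolate. Selective saponification of the α-aryloxy ethyl ester (LiOH, 1.1 equiv, THF/H2O, 0 °C) gives the trans acid F4. (COCl)2 with catalytic DMF in CH2Cl2 gives the acid chloride F5. Et3N in toluene at −78 °C eliminates HCl to the ketene F6, which is trapped in the same flask with EtOH. The enol so formed is protonated at C8' from the face opposite the pseudoaxial ring E, giving cis diester 10.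

3. Step 14. At 110 °C the C7 alkoxide may take over the neighbouring silyl group, the C–Br bond may be reduced while the carbinol is oxidised, or carbonate may strip aryl silyl ethers. The fallback runs from 21 to 22 and makes no new compound (F0). Ring B is closed by Buchwald–Hartwig etherification (Pd(OAc)2, 2-(di-tert-butylphosphino)-1,1'-binaphthyl, K3PO4, toluene, 65 °C, high dilution against Heck coupling at the vinyl group). Here zerovalent palladium adds to the C–Br bond and the C–O bond forms by reductive elimination, at a much lower temperature and with a weaker base, again with retention at C7.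

Further compounds
F1 | step 4 | methyl 3-{2-[(4S)-4-benzyl-2-oxo-1,3-oxazolidin-3-yl]-2-oxoethoxy}-4-bromobenzoate | COC(=O)c1ccc(Br)c(c1)OCC(=O)N1C(=O)OC[C@@H]1Cc1ccccc1
F2 | step 4 | syn aldol adduct (8'S,7'R) of F1 with 2, C7' OH free, (S)-auxiliary on C9' | COC(=O)c1ccc(Br)c(c1)O[C@H](C(=O)N1C(=O)OC[C@@H]1Cc1ccccc1)[C@@H](c1ccc(O[Si](C(C)C)(C(C)C)C(C)C)c(O[Si](C(C)C)(C(C)C)C(C)C)c1)O
F3 | step 4 | ethyl (2S,3R)-2-[2-bromo-5-(methoxycarbonyl)phenoxy]-3-hydroxy-3-[3,4-bis(triisopropylsilyloxy)phenyl]propanoate | COC(=O)c1ccc(Br)c(c1)O[C@H](C(=O)OCC)[C@@H](c1ccc(O[Si](C(C)C)(C(C)C)C(C)C)c(O[Si](C(C)C)(C(C)C)C(C)C)c1)O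
F4 | step 5 | trans C9' acid, ring C methyl ester kept (7'R,8'S) | COC(=O)c1ccc2c(c1)O[C@H](C(=O)O)[C@@H](c1ccc(O[Si](C(C)C)(C(C)C)C(C)C)c(O[Si](C(C)C)(C(C)C)C(C)C)c1)O2
F5 | step 5 | trans C9' acid chloride (7'R,8'S) | COC(=O)c1ccc2c(c1)O[C@H](C(=O)Cl)[C@@H](c1ccc(O[Si](C(C)C)(C(C)C)C(C)C)c(O[Si](C(C)C)(C(C)C)C(C)C)c1)O2
F6 | step 5 | C8' ketene, C7' R | COC(=O)c1ccc2c(c1)OC(=C=O)[C@@H](c1ccc(O[Si](C(C)C)(C(C)C)C(C)C)c(O[Si](C(C)C)(C(C)C)C(C)C)c1)O2
F0 | step 14 | none | none
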